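**Retrosynthetic overview**
- The target bichalcone comes from a tetra-MOM bichalcone by acid removal of all four acetals.
- Both enone Cα=Cβ bonds are disconnected at once: a double Claisen–Schmidt aldol condensation of a diaryl-ether bis-acetophenone with two equivalents of 4-(methoxymethoxy)benzaldehyde.
- The diaryl ether C–O bond is disconnected by SNAr: a ring A phenol (5-hydroxy-4-methoxy-2-MOM-oxyacetophenone) plus 4-fluoro-2-MOM-oxyacetophenone (ring A').
- The ring A phenol comes from vanillin by Dakin oxidation, regioselective Friedel–Crafts acetylation, and chelation-controlled benzyl/MOM differentiation of the two hydroxyls.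
- No ring is formed; all four benzene rings are bought. Assembly order: ring A functionalised, then the A–O–A' ether, then both rings B attached in one aldol operation, then deprotection.

Assumption: the target has no stereocentre, so "single enantiomer" is read as the single (E,E) double-bond isomer drawn.

**Route**

Step 1
Reactants: 1 vanillin (4-hydroxy-3-methoxybenzaldehyde)
Product: 3 2-methoxybenzene-1,4-diol (methoxyhydroquinone), via 4-hydroxy-3-methoxyphenyl formate 2 (not isolated)
Conditions: 30% aq. H2O2, aq. NaOH, 0 °C → rt, N2; then aq. HCl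
Reagents that add atoms: hydrogen peroxide, OO
Why: Dakin oxidation — hydroperoxide adds to the aldehyde of the electron-rich para-hydroxyaryl ring, the aryl group migrates to oxygen (Baeyer–Villiger type) to give formate 2, and this is saponified in the same flask.

Step 2
Reactants: 3 2-methoxybenzene-1,4-diol
Product: 4 1-(2,5-dihydroxy-4-methoxyphenyl)ethanone
Conditions: AcOH, BF3·OEt2, 90 °C, N2; then aq. NaOAc
Reagents that add atoms: acetic acid, CC(=O)O
Why: BF3-mediated Friedel–Crafts (Fries-type) C-acetylation goes to the only ring position that is both ortho to a hydroxyl and para to the methoxy group, and the chelated ortho-hydroxy ketone formed is deactivated towards a second acylation.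

Step 3
Reactants: 4 1-(2,5-dihydroxy-4-methoxyphenyl)ethanone
Product: 5 1-[5-(benzyloxy)-2-hydroxy-4-methoxyphenyl]ethanone
Conditions: BnBr (1.05 equiv), K2CO3 (1.1 equiv), acetone, reflux
Reagents that add atoms: benzyl bromide, BrCc1ccccc1
Why: Williamson ether synthesis in which the 2-OH is tied up in a hydrogen bond to the ketone, so a weak base and one equivalent of halide alkylate only the free 5-OH.

Step 4
Reactants: 5 1-[5-(benzyloxy)-2-hydroxy-4-methoxyphenyl]ethanone
Product: 6 1-[5-(benzyloxy)-4-methoxy-2-(methoxymethoxy)phenyl]ethanone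
Conditions: NaH (1.1 equiv), MOMCl, DMF, 0 °C → rt
Reagents that add atoms: chloromethyl methyl ether, COCCl
Why: MOM protection (O-alkylation of a phenoxide) — NaH fully deprotonates the chelated phenol, which is far more acidic than the methyl ketone, and the phenoxide is trapped by the reactive α-chloro ether.

Step 5
Reactants: 6 1-[5-(benzyloxy)-4-methoxy-2-(methoxymethoxy)phenyl]ethanone
Product: 7 1-[5-hydroxy-4-methoxy-2-(methoxymethoxy)phenyl]ethanone
Conditions: H2 (1 atm), 10% Pd/C, EtOAc, rt
Reagents that add atoms: none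
Why: Catalytic hydrogenolysis cleaves the benzyl ether much faster than it touches the electron-rich aryl ketone, and the MOM acetal is inert in neutral EtOAc.

Step 6
Reactants: 8 1-(4-fluoro-2-hydroxyphenyl)ethanone
Product: 9 1-[4-fluoro-2-(methoxymethoxy)phenyl]ethanone
Conditions: NaH (1.1 equiv), MOMCl, DMF, 0 °C → rt
Reagents that add atoms: chloromethyl methyl ether, COCCl
Why: MOM protection masks the phenol, which as a phenoxide would deactivate the ring towards the next SNAr step, and uses the same acetal that is removed at the end.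

Step 7
Reactants: 7 1-[5-hydroxy-4-methoxy-2-(methoxymethoxy)phenyl]ethanone; 9 1-[4-fluoro-2-(methoxymethoxy)phenyl]ethanone
Product: 10 1-{5-[4-acetyl-3-(methoxymethoxy)phenoxy]-4-methoxy-2-(methoxymethoxy)phenyl}ethanone
Conditions: K2CO3 (2 equiv), DMF, 120 °C, N2
Reagents that add atoms: none
Why: Nucleophilic aromatic substitution (addition–elimination) — the electron-rich phenoxide of 7 attacks the carbon bearing fluorine para to the acetyl group, which stabilises the Meisenheimer intermediate, and fluoride leaves.

Step 8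
Reactants: 11 4-hydroxybenzaldehyde
Product: 12 4-(methoxymethoxy)benzaldehyde
Conditions: MOMCl, K2CO3, acetone, rt
Reagents that add atoms: chloromethyl methyl ether, COCCl
Why: MOM protection of an unhindered acidic phenol, so that the aldehyde is not deactivated as its phenoxide in the basic aldol step.

Step 9
Reactants: 10 1-{5-[4-acetyl-3-(methoxymethoxy)phenoxy]-4-methoxy-2-(methoxymethoxy)phenyl}ethanone; 12 4-(methoxymethoxy)benzaldehyde (2.5 equiv)
Product: 14 tetra-MOM (E,E)-bichalcone (E)-1-{4-methoxy-2-(methoxymethoxy)-5-[3-(methoxymethoxy)-4-((E)-3-[4-(methoxymethoxy)phenyl]prop-2-enoyl)phenoxy]phenyl}-3-[4-(methoxymethoxy)phenyl]prop-2-en-1-one, via bis(β-hydroxy ketone) aldol adduct 13 (not isolated)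
Conditions: KOH (50% aq.), EtOH, rt, 24–48 h
Reagents that add atoms: none
Why: Double Claisen–Schmidt crossed aldol condensation — each methyl ketone enolate adds to the non-enolisable aldehyde and E1cB dehydration gives the conjugated, thermodynamically favoured E-enones, so no stereocentre survives.

Step 10
Reactants: 14 tetra-MOM (E,E)-bichalcone
Product: 15 target bichalcone, (E)-1-{2-hydroxy-5-[3-hydroxy-4-((E)-3-(4-hydroxyphenyl)prop-2-enoyl)phenoxy]-4-methoxyphenyl}-3-(4-hydroxyphenyl)prop-2-en-1-one
Conditions: 3 M aq. HCl, MeOH, 50 °C, monitored by TLC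
Reagents that add atoms: none
Why: Acid-catalysed acetal solvolysis (MOM cleavage) frees all four phenols, while the E-enones and the diaryl ether are stable to brief mild acid.

**Compound list**
1 | vanillin (4-hydroxy-3-methoxybenzaldehyde) | COc1cc(C=O)ccc1O | starting material
2 | 4-hydroxy-3-methoxyphenyl formate (not isolated) | COc1cc(OC=O)ccc1O | intermediate
3 | 2-methoxybenzene-1,4-diol | COc1cc(O)ccc1O | intermediate
4 | 1-(2,5-dihydroxy-4-methoxyphenyl)ethanone | CC(=O)c1cc(O)c(OC)cc1O | intermediate
5 | 1-[5-(benzyloxy)-2-hydroxy-4-methoxyphenyl]ethanone | CC(=O)c1cc(OCc2ccccc2)c(OC)cc1O | intermediate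
6 | 1-[5-(benzyloxy)-4-methoxy-2-(methoxymethoxy)phenyl]ethanone | CC(=O)c1cc(OCc2ccccc2)c(OC)cc1OCOC | intermediate
7 | 1-[5-hydroxy-4-methoxy-2-(methoxymethoxy)phenyl]ethanone | CC(=O)c1cc(O)c(OC)cc1OCOC | intermediate
8 | 1-(4-fluoro-2-hydroxyphenyl)ethanone | CC(=O)c1ccc(F)cc1O | starting material
9 | 1-[4-fluoro-2-(methoxymethoxy)phenyl]ethanone | CC(=O)c1ccc(F)cc1OCOC | intermediate
10 | 1-{5-[4-acetyl-3-(methoxymethoxy)phenoxy]-4-methoxy-2-(methoxymethoxy)phenyl}ethanone | CC(=O)c1cc(Oc2ccc(C(C)=O)c(OCOC)c2)c(OC)cc1OCOC | intermediate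
11 | 4-hydroxybenzaldehyde | O=Cc1ccc(O)cc1 | starting material
12 | 4-(methoxymethoxy)benzaldehyde | COCOc1ccc(C=O)cc1 | intermediate
13 | bis(β-hydroxy ketone) aldol adduct of 10 with two molecules of 12 (not isolated; carbinol centres unassigned, mixture of diastereomers) | COCOc1ccc(C(O)CC(=O)c2cc(Oc3ccc(C(=O)CC(O)c4ccc(OCOC)cc4)c(OCOC)c3)c(OC)cc2OCOC)cc1 | intermediate
14 | tetra-MOM (E,E)-bichalcone | COCOc1ccc(/C=C/C(=O)c2cc(Oc3ccc(C(=O)/C=C/c4ccc(OCOC)cc4)c(OCOC)c3)c(OC)cc2OCOC)cc1 | intermediate
15 | target bichalcone (both enones E) | COc1cc(O)c(C(=O)/C=C/c2ccc(O)cc2)cc1Oc1ccc(C(=O)/C=C/c2ccc(O)cc2)c(O)c1 | target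

**Totals**
Total step count: 10.
Longest linear sequence: 8 steps (steps 1, 2, 3, 4, 5, 7, 9, 10 from vanillin).

**Three steps most likely to fail, with fallbacks**

Step 7 (SNAr). The fluoride is only moderately activated and both partners carry enolisable methyl ketones, so conversion may stall or aldol by-products may form at 120 °C. The fallback sets out from 7 and switches from SNAr to a copper-catalysed Ullmann-type etherification. Commercial 1-(4-bromo-2-hydroxyphenyl)ethanone F7 is protected (NaH, MOMCl, DMF, 0 °C) to give 1-[4-bromo-2-(methoxymethoxy)phenyl]ethanone F8. F8 is then coupled with phenol 7 using CuI (10 mol %), N,N-dimethylglycine (30 mol %) and Cs2CO3 in dioxane at 90 °C. This pairs an electron-poor aryl bromide with an electron-rich phenol, which is the favourable polarity for this coupling, and it comes back to the route at 10.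

Step 2 (Friedel–Crafts acetylation). The hydroquinone is air-sensitive, and over-acylation or regioisomers are conceivable. The fallback sets out from 1 and builds the ketone by halogen–metal exchange instead of electrophilic acylation.
- Vanillin is benzylated (BnBr, K2CO3, DMF) to 4-(benzyloxy)-3-methoxybenzaldehyde F1.
- Baeyer–Villiger oxidation (mCPBA, CH2Cl2) gives 4-(benzyloxy)-3-methoxyphenyl formate F2, which is not isolated but hydrolysed (KOH, MeOH/H2O) to 4-(benzyloxy)-3-methoxyphenol F3.
- NBS in MeCN at 0 °C brominates para to the methoxy group and ortho to the hydroxyl, giving 4-(benzyloxy)-2-bromo-5-methoxyphenol F4.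
- MOM protection (NaH, MOMCl, DMF) gives 1-(benzyloxy)-5-bromo-2-methoxy-4-(methoxymethoxy)benzene F5.
- Bromine–lithium exchange (n-BuLi, THF, −78 °C) gives 5-(benzyloxy)-4-methoxy-2-(methoxymethoxy)phenyllithium F6, which is quenched with N-methoxy-N-methylacetamide.

This comes back to the route at 6, bypassing steps 2–4.

Step 10 (global MOM removal). Four acetals must be cleaved without acid-induced cyclisation of the 2'-hydroxychalcone units to flavanones. The fallback sets out from 10 and takes the acetals off before the enones exist. Compound 10 is treated with 3 M HCl in MeOH at 50 °C to give 1-[5-(4-acetyl-3-hydroxyphenoxy)-2-hydroxy-4-methoxyphenyl]ethanone F9. F9 is then condensed directly with unprotected 4-hydroxybenzaldehyde 11 (excess 60% aq. KOH, EtOH, rt → 50 °C, then cold dilute HCl to pH 4). This passes through the unprotected bis(β-hydroxy ketone) aldol adduct F10, which is not isolated, and comes back to the route at 15. The enones then never see hot acid, at the cost of a lower-yielding aldol with the phenoxide-deactivated aldehyde.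

**Further compounds**
F1 | step 2 | 4-(benzyloxy)-3-methoxybenzaldehyde | COc1cc(C=O)ccc1OCc1ccccc1
F2 | step 2 | 4-(benzyloxy)-3-methoxyphenyl formate (not isolated) | COc1cc(OC=O)ccc1OCc1ccccc1
F3 | step 2 | 4-(benzyloxy)-3-methoxyphenol | COc1cc(O)ccc1OCc1ccccc1
F4 | step 2 | 4-(benzyloxy)-2-bromo-5-methoxyphenol | COc1cc(O)c(Br)cc1OCc1ccccc1
F5 | step 2 | 1-(benzyloxy)-5-bromo-2-methoxy-4-(methoxymethoxy)benzene | COCOc1cc(OC)c(OCc2ccccc2)cc1Br
F6 | step 2 | 5-(benzyloxy)-4-methoxy-2-(methoxymethoxy)phenyllithium (not isolated) | [Li]c1cc(OCc2ccccc2)c(OC)cc1OCOC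
F7 | step 7 | 1-(4-bromo-2-hydroxyphenyl)ethanone | CC(=O)c1ccc(Br)cc1O
F8 | step 7 | 1-[4-bromo-2-(methoxymethoxy)phenyl]ethanone | CC(=O)c1ccc(Br)cc1OCOC
F9 | step 10 | 1-[5-(4-acetyl-3-hydroxyphenoxy)-2-hydroxy-4-methoxyphenyl]ethanone | CC(=O)c1cc(Oc2ccc(C(C)=O)c(O)c2)c(OC)cc1O
F10 | step 10 | unprotected bis(β-hydroxy ketone) aldol adduct of F9 with two molecules of 11 (not isolated; carbinol centres unassigned) | Oc1ccc(C(O)CC(=O)c2cc(Oc3ccc(C(=O)CC(O)c4ccc(O)cc4)c(O)c3)c(OC)cc2O)cc1
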